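Locants: hydrindane C1–C7a (C1 carries the linker CH2 = C8, C3a the CH2OH, C4 the Br, C7 the CH3/OH; ring B = its cyclohexane, ring C = its cyclopentane); ring A = C1′–C6′ (C1′ OAc, C3′ Me2, C4′ Br).
Cuts, last bond first: O–acetyl and O–Si; the C–H bonds at C4′ and C4 (each CHBr stands for a C(Br)CO2H centre); the lactone bond C1′–O and the alkene C8=C1′ (cross-metathesis); C1–C8 and C7a–H (vinylation of a C1 boronate made by hydroboration); C7–CH3; ring B at C3a–C4 and C5–C6, ring A at C3′–C4′ and C5′–C6′ (two Diels–Alder retrons with 2-bromoacrolein).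
Forward: a bought cyclopentene (ring C) is turned into a 2-silyloxydiene and the [4+2] closes ring B; the halves 19 (hydrindane) and 25 (ring A, same [4+2] on the mesityl oxide dienol ether) are joined at C8=C1′ and tied by a bridged lactone; both carboxyl helpers are then cut out.
Stereochemistry: C3a and the C4′ helper centre come from one chiral oxazaborolidinium catalyst; C7 (equatorial methyl attack), C7a and C1 (syn hydroboration, retentive vinylation) are relayed from C3a; C1′ is relayed from C4′ through the lactone; C4 and C4′ are finally set by axial hydrogen-atom delivery to α-bromo radicals.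
Enabling feature: in ring B the oxygen-bearing C7 and the bromine-bearing C4 are 1,4 to each other and C4 sits next to the quaternary ring-fusion carbon C3a, so C6–C7–C7a–C3a is a 2-silyloxydiene standing on ring C and C4–C5 is 2-bromoacrolein ("para" orientation), whose formyl group is only an activating helper that later leaves as CO2.

Key step: step 5

Remark: TBS = tert-butyldimethylsilyl, TIPS = triisopropylsilyl, Bpin = 4,4,5,5-tetramethyl-1,3,2-dioxaborolan-2-yl.
Remark: 2-bromoacrolein (7) is treated as a catalogue reagent, distilled before use.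
Remark: the (S)-oxazaborolidine is written from its usual sense of induction with 2-bromoacrolein (both adducts then carry an R bromo-formyl carbon); the (R)-catalyst would be taken if the sense were opposite.
Remark: steps 12–15 (ring A) run in parallel with steps 1–11.

Step 1
Reactants: 1 2-bromocyclopent-1-ene-1-carbaldehyde
Product: 2 (2-bromocyclopent-1-en-1-yl)methanol
Conditions: NaBH4, MeOH, 0 °C
Reagents that add atoms: none
Why: Borohydride 1,2-reduction of the aldehyde, which leaves the vinyl bromide untouched and creates no stereocentre.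

Step 2
Reactants: 2 (2-bromocyclopent-1-en-1-yl)methanol
Product: 3 1-bromo-2-(TBSOCH2)cyclopent-1-ene
Conditions: TBSCl, imidazole, DMF, 23 °C
Reagents that add atoms: tert-butyldimethylsilyl chloride, CC(C)(C)[Si](C)(C)Cl
Why: Imidazole-promoted silylation masks the allylic alcohol, which would otherwise close onto the later cis-acetyl group to give a furan.

Step 3
Reactants: 3 1-bromo-2-(TBSOCH2)cyclopent-1-ene
Product: 5 1-[2-(TBSOCH2)cyclopent-1-en-1-yl]ethan-1-one, via alkenyllithium 4 (not isolated)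
Conditions: t-BuLi (2.1 equiv), Et2O, −78 °C; MeC(O)N(OMe)Me, −78 → 0 °C; aq NH4Cl
Reagents that add atoms: N-methoxy-N-methylacetamide, CC(=O)N(C)OC
Why: Bromine–lithium exchange followed by Weinreb ketone synthesis, in which the chelated tetrahedral adduct stops the addition at the ketone stage.

Step 4
Reactants: 5 1-[2-(TBSOCH2)cyclopent-1-en-1-yl]ethan-1-one
Product: 6 1-(TBSOCH2)-2-[1-(TIPSO)ethenyl]cyclopent-1-ene
Conditions: TIPSOTf, Et3N, CH2Cl2, 0 °C
Reagents that add atoms: triisopropylsilyl trifluoromethanesulfonate, CC(C)[Si](C(C)C)(C(C)C)OS(=O)(=O)C(F)(F)F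
Why: Soft enolisation (silyl triflate and amine) at the acetyl CH3, the kinetic site, gives the cross-conjugated 2-silyloxydiene.

Step 5
Reactants: 6 1-(TBSOCH2)-2-[1-(TIPSO)ethenyl]cyclopent-1-ene; 7 2-bromoprop-2-enal (2-bromoacrolein)
Product: 8 (3aS,4R)-4-bromo-3a-(TBSOCH2)-7-(TIPSO)-2,3,3a,4,5,6-hexahydro-1H-indene-4-carbaldehyde
Conditions: (S)-3,3-diphenyl-1-(2-methylphenyl)tetrahydro-1H,3H-pyrrolo[1,2-c][1,3,2]oxazaborole (20 mol %), (CF3SO2)2NH (17 mol %), CH2Cl2, −78 → −40 °C
Reagents that add atoms: none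
Why: The N-protonated oxazaborolidine binds the formyl oxygen of 7 and the diene adds to the unshielded enal face in a concerted but asynchronous normal-demand [4+2] cycloaddition in which C6–C5 bonding runs ahead of C3a–C4; the closest known reaction type is the oxazaborolidinium-catalysed enantioselective Diels–Alder reaction of 2-silyloxy-1,3-dienes with 2-bromoacrolein. Ring B is the only ring closed, by suprafacial [π4s+π2s] cycloaddition onto the diene standing on ring C, which also makes the quaternary C3a and its brominated neighbour C4 in one event. C3a is controlled by the catalyst-selected enal face combined with the bromine-endo (formyl-exo) approach usual for 2-bromoacrolein, which places CHO cis to CH2OTBS; C4 is formed as 4R by the same approach but is of no consequence because it is set again in step 8. The step needs "para" regiochemistry, which is secured because both the silyloxy group at C7 and the dialkyl substitution at C3a make C6 the nucleophilic terminus that attacks the enal β-carbon. It also needs ring closure to win over silyl transfer after the first bond (Mukaiyama–Michael pathway), which the bulky triisopropylsilyl group and the low temperature should favour. The diene is achiral and ring C carries no stereocentre yet, so no substrate bias has to be overcome.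

Step 6
Reactants: 8 (3aS,4R)-4-bromo-3a-(TBSOCH2)-7-(TIPSO)-2,3,3a,4,5,6-hexahydro-1H-indene-4-carbaldehyde
Product: 9 (3aS,4R)-4-bromo-3a-(TBSOCH2)-7-oxo-3,3a,4,5,6,7-hexahydro-2H-indene-4-carbaldehyde
Conditions: Pd(OAc)2 (1.2 equiv), DMSO, 50 °C
Reagents that add atoms: none
Why: Saegusa–Ito oxidation of the regiodefined enol silane, in which β-hydride elimination from the palladium enolate at C7a can only go toward C1 because C3a is quaternary, so the C1=C7a enone should result.

Step 7
Reactants: 9 (3aS,4R)-4-bromo-3a-(TBSOCH2)-7-oxo-3,3a,4,5,6,7-hexahydro-2H-indene-4-carbaldehyde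
Product: 10 (3aS,4R)-4-bromo-3a-(TBSOCH2)-7-oxo-3,3a,4,5,6,7-hexahydro-2H-indene-4-carboxylic acid
Conditions: NaClO2, NaH2PO4, 2-methyl-2-butene, t-BuOH/H2O, 0 → 23 °C
Reagents that add atoms: sodium chlorite, [Na+].[O-]Cl=O
Why: Pinnick oxidation of the non-enolisable α-bromo aldehyde, with the alkene scavenger protecting the enone from hypochlorite.

Step 8
Reactants: 10 (3aS,4R)-4-bromo-3a-(TBSOCH2)-7-oxo-3,3a,4,5,6,7-hexahydro-2H-indene-4-carboxylic acid
Product: 13 (3aS,4S)-4-bromo-3a-(TBSOCH2)-2,3,3a,4,5,6-hexahydro-7H-inden-7-one, via acid chloride 11 (not isolated), via thiohydroxamate ester 12 (not isolated)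
Conditions: (COCl)2, DMF (cat.), CH2Cl2, 0 → 23 °C; sodium 2-pyridinethiolate 1-oxide, DMAP (cat.), PhH, dark; t-BuSH, hν (tungsten lamp), 23 °C
Reagents that add atoms: none
Why: Barton reductive decarboxylation, in which the acyloxy radical loses CO2 and the α-bromo C4 radical takes hydrogen from t-BuSH along the axial path anti to the axial C3a–CH2OTBS bond, so that bromine should end equatorial and cis to CH2OTBS (4S), the thiyl chain carrier being unable to abstract bromine.

Step 9
Reactants: 13 (3aS,4S)-4-bromo-3a-(TBSOCH2)-2,3,3a,4,5,6-hexahydro-7H-inden-7-one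
Product: 14 (3aS,4S,7R)-4-bromo-3a-(TBSOCH2)-7-methyl-3,3a,4,5,6,7-hexahydro-2H-inden-7-ol
Conditions: MeLi, CeCl3, THF, −78 °C
Reagents that add atoms: methyllithium, [Li]C
Why: Organocerium 1,2-addition to the enone, in which the axial CH2OTBS group at C3a blocks the syn-axial approach so that methyl enters equatorially and the new C7 hydroxyl is axial and cis to CH2OTBS (7R).

Step 10
Reactants: 14 (3aS,4S,7R)-4-bromo-3a-(TBSOCH2)-7-methyl-3,3a,4,5,6,7-hexahydro-2H-inden-7-ol
Product: 16 (1R,3aS,4S,7R,7aS)-4-bromo-7-methyl-1-(Bpin)-3a-(TBSOCH2)octahydro-1H-inden-7-ol, via alkylborane 15 (not isolated)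
Conditions: BH3·SMe2 (3 equiv), THF, 0 → 23 °C; pinacol, 23 °C
Reagents that add atoms: borane–dimethyl sulfide, [BH3-][S+](C)C; pinacol, CC(C)(O)C(C)(C)O
Why: Hydroboration (syn addition) puts boron on the less substituted C1 and hydrogen on C7a from the face opposite the two axial groups (C3a–CH2OTBS and C7–O), which should give the trans ring fusion with the C1–B bond cis to H-7a, and alcoholysis with pinacol gives the boronic ester.

Step 11
Reactants: 16 (1R,3aS,4S,7R,7aS)-4-bromo-7-methyl-1-(Bpin)-3a-(TBSOCH2)octahydro-1H-inden-7-ol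
Product: 19 (1S,3aS,4S,7R,7aS)-4-bromo-1-ethenyl-7-methyl-3a-(TBSOCH2)octahydro-1H-inden-7-ol, via vinyl boronate complex 17 (not isolated), via iodo boronate 18 (not isolated)
Conditions: CH2=CHMgBr (4 equiv), THF/DMSO 1:1, 23 °C; I2, THF, 0 °C; NaOMe, MeOH, 0 → 23 °C
Reagents that add atoms: vinylmagnesium bromide, C=C[Mg]Br
Why: Zweifel olefination, in which iodine triggers the 1,2-shift of C1 from boron to carbon with retention and methoxide-induced anti elimination then leaves the vinyl group on the face that boron occupied.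

Step 12
Reactants: 20 4-methylpent-3-en-2-one (mesityl oxide)
Product: 21 4-methyl-2-(TIPSO)penta-1,3-diene
Conditions: TIPSOTf, Et3N, CH2Cl2, 0 °C
Reagents that add atoms: triisopropylsilyl trifluoromethanesulfonate, CC(C)[Si](C(C)C)(C(C)C)OS(=O)(=O)C(F)(F)F
Why: Soft enolisation of mesityl oxide at its acetyl CH3 gives the cross-conjugated 2-silyloxydiene without any stereocentre.

Step 13
Reactants: 21 4-methyl-2-(TIPSO)penta-1,3-diene; 7 2-bromoprop-2-enal (2-bromoacrolein)
Product: 23 (1R)-1-bromo-2,2-dimethyl-4-oxocyclohexane-1-carbaldehyde, via enol silane adduct 22 (not isolated)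
Conditions: (S)-3,3-diphenyl-1-(2-methylphenyl)tetrahydro-1H,3H-pyrrolo[1,2-c][1,3,2]oxazaborole (20 mol %), (CF3SO2)2NH (17 mol %), CH2Cl2, −78 → −40 °C; 1 M HCl, THF, 0 °C
Reagents that add atoms: none
Why: The same oxazaborolidinium-catalysed Diels–Alder reaction as in step 5, in which the silyloxy group and the gem-dimethyl terminus both send the enal α-carbon to the CMe2 end, the catalyst-selected enal face sets the only stereocentre (1R), and acid hydrolysis of the enol silane unveils the ketone.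

Step 14
Reactants: 23 (1R)-1-bromo-2,2-dimethyl-4-oxocyclohexane-1-carbaldehyde
Product: 24 (1R)-1-bromo-2,2-dimethyl-4-oxocyclohexane-1-carboxylic acid
Conditions: NaClO2, NaH2PO4, 2-methyl-2-butene, t-BuOH/H2O, 0 → 23 °C
Reagents that add atoms: sodium chlorite, [Na+].[O-]Cl=O
Why: Pinnick oxidation, which is chemoselective for the aldehyde beside the ketone and leaves the quaternary stereocentre untouched.

Step 15
Reactants: 24 (1R)-1-bromo-2,2-dimethyl-4-oxocyclohexane-1-carboxylic acid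
Product: 25 (1R)-1-bromo-2,2-dimethyl-4-methylidenecyclohexane-1-carboxylic acid
Conditions: Ph3PCH3Br, KHMDS (3 equiv each), THF, 0 → 23 °C; 1 M HCl work-up
Reagents that add atoms: methylenetriphenylphosphorane, C=P(c1ccccc1)(c1ccccc1)c1ccccc1
Why: Wittig methylenation of the unhindered ketone, in which the carboxylate salt and the neopentyl tertiary bromide should not react with the ylide at this temperature and no stereocentre is formed.

Step 16
Reactants: 19 (1S,3aS,4S,7R,7aS)-4-bromo-1-ethenyl-7-methyl-3a-(TBSOCH2)octahydro-1H-inden-7-ol; 25 (1R)-1-bromo-2,2-dimethyl-4-methylidenecyclohexane-1-carboxylic acid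
Product: 26 (1R)-1-bromo-4-{[(1S,3aS,4S,7R,7aS)-4-bromo-7-hydroxy-7-methyl-3a-(TBSOCH2)octahydro-1H-inden-1-yl]methylidene}-2,2-dimethylcyclohexane-1-carboxylic acid (E/Z mixture)
Conditions: 25 (3 equiv), second-generation Hoveyda–Grubbs catalyst (10 mol %), CH2Cl2, 40 °C
Reagents that add atoms: none
Why: Olefin cross-metathesis of a monosubstituted alkene and a 1,1-disubstituted alkene to a trisubstituted alkene, whose geometry is of no consequence because C8 becomes CH2 and C1′ is set in step 17.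

Step 17
Reactants: 26 (1R)-1-bromo-4-{[(1S,3aS,4S,7R,7aS)-4-bromo-7-hydroxy-7-methyl-3a-(TBSOCH2)octahydro-1H-inden-1-yl]methylidene}-2,2-dimethylcyclohexane-1-carboxylic acid
Product: 27 (1S,4R)-4-bromo-1-{[(1S,3aS,4S,7R,7aS)-4-bromo-7-hydroxy-7-methyl-3a-(TBSOCH2)octahydro-1H-inden-1-yl]methyl}-5,5-dimethyl-2-oxabicyclo[2.2.2]octan-3-one
Conditions: [N,N′-bis(3,5-di-tert-butylsalicylidene)-1,2-cyclohexanediaminato]cobalt (3 mol %), N-fluoro-2,4,6-trimethylpyridinium triflate (1.5 equiv), PhSiH3 (1.5 equiv), PhCF3, 23 °C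
Reagents that add atoms: none
Why: Cobalt-hydride hydrogen-atom transfer to C8 gives the tertiary C1′ radical, which after one-electron oxidation is captured by the carboxylate on C4′ (radical-polar crossover hydroacyloxylation), and since the tether reaches only the face of ring A that carries the carboxyl group, C1′–O should be set cis to it in the bridged lactone while the axial C7 hydroxyl on the far face of the hydrindane cannot compete.

Step 18
Reactants: 27 (1S,4R)-4-bromo-1-{[(1S,3aS,4S,7R,7aS)-4-bromo-7-hydroxy-7-methyl-3a-(TBSOCH2)octahydro-1H-inden-1-yl]methyl}-5,5-dimethyl-2-oxabicyclo[2.2.2]octan-3-one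
Product: 29 (1S,4S)-4-bromo-1-{[(1S,3aS,4S,7R,7aS)-4-bromo-7-hydroxy-7-methyl-3a-(TBSOCH2)octahydro-1H-inden-1-yl]methyl}-3,3-dimethylcyclohexan-1-ol, via hydroxy acid 28 (not isolated)
Conditions: LiOH, THF/H2O, 23 °C; 1 M HCl; then 9-mesityl-10-phenylacridinium tetrafluoroborate (5 mol %), (PhS)2 (10 mol %), i-Pr2NEt (20 mol %), CF3CH2OH, 450 nm LED, 23 °C
Reagents that add atoms: none
Why: Saponification of the strained bridged lactone followed by photoredox hydrodecarboxylation, in which the carboxylate is oxidised by the excited acridinium, CO2 is lost and the α-bromo C4′ radical takes hydrogen from thiophenol axially, anti to the axial C3′ methyl group, so that bromine should end equatorial and cis to the axial C1′ hydroxyl (4′S).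

Step 19
Reactants: 29 (1S,4S)-4-bromo-1-{[(1S,3aS,4S,7R,7aS)-4-bromo-7-hydroxy-7-methyl-3a-(TBSOCH2)octahydro-1H-inden-1-yl]methyl}-3,3-dimethylcyclohexan-1-ol
Product: 30 (1S,4S)-4-bromo-1-{[(1S,3aS,4S,7R,7aS)-4-bromo-7-hydroxy-7-methyl-3a-(TBSOCH2)octahydro-1H-inden-1-yl]methyl}-3,3-dimethylcyclohexyl acetate
Conditions: Ac2O, DMAP, Et3N, CH2Cl2, 40 °C
Reagents that add atoms: acetic anhydride, CC(=O)OC(C)=O
Why: DMAP-catalysed acylation of the more accessible tertiary hydroxyl at C1′, while the C7 hydroxyl, axial, 1,3-diaxial to CH2OTBS and flanked by the ring fusion, should stay free.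

Step 20
Reactants: 30 (1S,4S)-4-bromo-1-{[(1S,3aS,4S,7R,7aS)-4-bromo-7-hydroxy-7-methyl-3a-(TBSOCH2)octahydro-1H-inden-1-yl]methyl}-3,3-dimethylcyclohexyl acetate
Product: 31 (1S,4S)-4-bromo-1-{[(1S,3aS,4S,7R,7aS)-4-bromo-7-hydroxy-3a-(hydroxymethyl)-7-methyloctahydro-1H-inden-1-yl]methyl}-3,3-dimethylcyclohexyl acetate
Conditions: HF·pyridine, pyridine, THF, 0 → 23 °C
Reagents that add atoms: none
Why: Fluoride cleavage of the primary silyl ether under buffered conditions that the tertiary acetate, the tertiary alcohol and the two secondary bromides should survive.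

Compound list
1 | 2-bromocyclopent-1-ene-1-carbaldehyde | O=CC1=C(Br)CCC1 | starting material
2 | (2-bromocyclopent-1-en-1-yl)methanol | OCC1=C(Br)CCC1 | intermediate
3 | 1-bromo-2-(TBSOCH2)cyclopent-1-ene | CC(C)(C)[Si](C)(C)OCC1=C(Br)CCC1 | intermediate
4 | [2-(TBSOCH2)cyclopent-1-en-1-yl]lithium | [Li]C1=C(CO[Si](C)(C)C(C)(C)C)CCC1 | intermediate
5 | 1-[2-(TBSOCH2)cyclopent-1-en-1-yl]ethan-1-one | CC(=O)C1=C(CO[Si](C)(C)C(C)(C)C)CCC1 | intermediate
6 | 1-(TBSOCH2)-2-[1-(TIPSO)ethenyl]cyclopent-1-ene | C=C(O[Si](C(C)C)(C(C)C)C(C)C)C1=C(CO[Si](C)(C)C(C)(C)C)CCC1 | intermediate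
7 | 2-bromoprop-2-enal (2-bromoacrolein) | C=C(Br)C=O | starting material
8 | (3aS,4R)-4-bromo-3a-(TBSOCH2)-7-(TIPSO)-2,3,3a,4,5,6-hexahydro-1H-indene-4-carbaldehyde (CHO cis to CH2OTBS) | C1CC[C@]2(CO[Si](C)(C)C(C)(C)C)[C@@](Br)(C=O)CCC(O[Si](C(C)C)(C(C)C)C(C)C)=C21 | intermediate
9 | (3aS,4R)-4-bromo-3a-(TBSOCH2)-7-oxo-3,3a,4,5,6,7-hexahydro-2H-indene-4-carbaldehyde | C1CC[C@]2(CO[Si](C)(C)C(C)(C)C)[C@@](Br)(C=O)CCC(=O)C2=1 | intermediate
10 | (3aS,4R)-4-bromo-3a-(TBSOCH2)-7-oxo-3,3a,4,5,6,7-hexahydro-2H-indene-4-carboxylic acid | C1CC[C@]2(CO[Si](C)(C)C(C)(C)C)[C@@](Br)(C(=O)O)CCC(=O)C2=1 | intermediate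
11 | acid chloride of 10 | C1CC[C@]2(CO[Si](C)(C)C(C)(C)C)[C@@](Br)(C(=O)Cl)CCC(=O)C2=1 | intermediate
12 | 2-thioxopyridin-1(2H)-yl ester of 10 | C1CC[C@]2(CO[Si](C)(C)C(C)(C)C)[C@@](Br)(C(=O)ON3C=CC=CC3=S)CCC(=O)C2=1 | intermediate
13 | (3aS,4S)-4-bromo-3a-(TBSOCH2)-2,3,3a,4,5,6-hexahydro-7H-inden-7-one (Br cis to CH2OTBS) | C1CC[C@]2(CO[Si](C)(C)C(C)(C)C)[C@@H](Br)CCC(=O)C2=1 | intermediate
14 | (3aS,4S,7R)-4-bromo-3a-(TBSOCH2)-7-methyl-3,3a,4,5,6,7-hexahydro-2H-inden-7-ol (OH cis to CH2OTBS) | C1CC[C@]2(CO[Si](C)(C)C(C)(C)C)[C@@H](Br)CC[C@@](C)(O)C2=1 | intermediate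
15 | [(1R,3aS,4S,7R,7aS)-4-bromo-7-hydroxy-7-methyl-3a-(TBSOCH2)octahydro-1H-inden-1-yl]borane | [BH2][C@@H]1CC[C@]2(CO[Si](C)(C)C(C)(C)C)[C@@H](Br)CC[C@@](C)(O)[C@@H]12 | intermediate
16 | (1R,3aS,4S,7R,7aS)-4-bromo-7-methyl-1-(Bpin)-3a-(TBSOCH2)octahydro-1H-inden-7-ol (trans ring fusion, boron cis to H-7a) | CC1(C)OB(OC1(C)C)[C@@H]2CC[C@]3(CO[Si](C)(C)C(C)(C)C)[C@@H](Br)CC[C@@](C)(O)[C@@H]23 | intermediate
17 | magnesium salt of the vinyl boronate complex of 16 (C7 alkoxide) | [Mg+2].C=C[B-]1(OC(C)(C)C(C)(C)O1)[C@@H]2CC[C@]3(CO[Si](C)(C)C(C)(C)C)[C@@H](Br)CC[C@@](C)([O-])[C@@H]23 | intermediate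
18 | 1-[2-iodo-1-(Bpin)ethyl] analogue of 19 (ring configuration as in 19) | ICC(B1OC(C)(C)C(C)(C)O1)[C@@H]2CC[C@]3(CO[Si](C)(C)C(C)(C)C)[C@@H](Br)CC[C@@](C)(O)[C@@H]23 | intermediate
19 | (1S,3aS,4S,7R,7aS)-4-bromo-1-ethenyl-7-methyl-3a-(TBSOCH2)octahydro-1H-inden-7-ol | C=C[C@@H]1CC[C@]2(CO[Si](C)(C)C(C)(C)C)[C@@H](Br)CC[C@@](C)(O)[C@@H]12 | intermediate
20 | 4-methylpent-3-en-2-one (mesityl oxide) | CC(=O)C=C(C)C | starting material
21 | 4-methyl-2-(TIPSO)penta-1,3-diene | C=C(O[Si](C(C)C)(C(C)C)C(C)C)C=C(C)C | intermediate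
22 | (1R)-1-bromo-2,2-dimethyl-4-(TIPSO)cyclohex-3-ene-1-carbaldehyde | CC(C)[Si](C(C)C)(C(C)C)OC1=CC(C)(C)[C@@](Br)(C=O)CC1 | intermediate
23 | (1R)-1-bromo-2,2-dimethyl-4-oxocyclohexane-1-carbaldehyde | O=C1CC[C@](Br)(C=O)C(C)(C)C1 | intermediate
24 | (1R)-1-bromo-2,2-dimethyl-4-oxocyclohexane-1-carboxylic acid | O=C1CC[C@](Br)(C(=O)O)C(C)(C)C1 | intermediate
25 | (1R)-1-bromo-2,2-dimethyl-4-methylidenecyclohexane-1-carboxylic acid | C=C1CC[C@](Br)(C(=O)O)C(C)(C)C1 | intermediate
26 | (1R)-1-bromo-4-{[(1S,3aS,4S,7R,7aS)-4-bromo-7-hydroxy-7-methyl-3a-(TBSOCH2)octahydro-1H-inden-1-yl]methylidene}-2,2-dimethylcyclohexane-1-carboxylic acid (E/Z mixture) | C1(=C[C@@H]2CC[C@]3(CO[Si](C)(C)C(C)(C)C)[C@@H](Br)CC[C@@](C)(O)[C@@H]23)CC[C@](Br)(C(=O)O)C(C)(C)C1 | intermediate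
27 | (1S,4R)-4-bromo-1-{[(1S,3aS,4S,7R,7aS)-4-bromo-7-hydroxy-7-methyl-3a-(TBSOCH2)octahydro-1H-inden-1-yl]methyl}-5,5-dimethyl-2-oxabicyclo[2.2.2]octan-3-one | O=C1O[C@]2(C[C@@H]3CC[C@]4(CO[Si](C)(C)C(C)(C)C)[C@@H](Br)CC[C@@](C)(O)[C@@H]34)CC[C@@]1(Br)C(C)(C)C2 | intermediate
28 | (1R,4S)-1-bromo-4-{[(1S,3aS,4S,7R,7aS)-4-bromo-7-hydroxy-7-methyl-3a-(TBSOCH2)octahydro-1H-inden-1-yl]methyl}-4-hydroxy-2,2-dimethylcyclohexane-1-carboxylic acid (OH cis to CO2H) | O[C@]1(C[C@@H]2CC[C@]3(CO[Si](C)(C)C(C)(C)C)[C@@H](Br)CC[C@@](C)(O)[C@@H]23)CC[C@](Br)(C(=O)O)C(C)(C)C1 | intermediate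
29 | (1S,4S)-4-bromo-1-{[(1S,3aS,4S,7R,7aS)-4-bromo-7-hydroxy-7-methyl-3a-(TBSOCH2)octahydro-1H-inden-1-yl]methyl}-3,3-dimethylcyclohexan-1-ol | O[C@]1(C[C@@H]2CC[C@]3(CO[Si](C)(C)C(C)(C)C)[C@@H](Br)CC[C@@](C)(O)[C@@H]23)CC[C@H](Br)C(C)(C)C1 | intermediate
30 | (1S,4S)-4-bromo-1-{[(1S,3aS,4S,7R,7aS)-4-bromo-7-hydroxy-7-methyl-3a-(TBSOCH2)octahydro-1H-inden-1-yl]methyl}-3,3-dimethylcyclohexyl acetate | CC(=O)O[C@]1(C[C@@H]2CC[C@]3(CO[Si](C)(C)C(C)(C)C)[C@@H](Br)CC[C@@](C)(O)[C@@H]23)CC[C@H](Br)C(C)(C)C1 | intermediate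
31 | (1S,4S)-4-bromo-1-{[(1S,3aS,4S,7R,7aS)-4-bromo-7-hydroxy-3a-(hydroxymethyl)-7-methyloctahydro-1H-inden-1-yl]methyl}-3,3-dimethylcyclohexyl acetate | CC(=O)O[C@]1(C[C@@H]2CC[C@]3(CO)[C@@H](Br)CC[C@@](C)(O)[C@@H]23)CC[C@H](Br)C(C)(C)C1 | target

Total steps: 20. Longest linear sequence: 16 steps (steps 1–11, then 16–20); steps 12–15 form the ring A branch.

Steps most likely to fail

Step 5. The tetrasubstituted diene terminus may react too slowly, so that silyl transfer after the first C–C bond (open-chain Michael product) or leakage between endo and exo approach erodes the yield and the enantiomeric purity at C3a. The fallback sets out from 6 and comes back at 8. The cycloaddition is run without chiral control under the mixed Lewis acid AlBr3/AlMe3 (toluene/CH2Cl2, −20 °C), conditions suited to hindered 2-silyloxydienes, and should give 8 together with its mirror image, the enantiomeric adduct F1. Preparative chromatography on a chiral stationary phase then returns 8, and F1 is set aside.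

Step 16. Cross-metathesis between an α-branched vinyl group and a 1,1-disubstituted alkene may stall, with catalyst decay and double-bond migration taking over. The fallback sets out from 13 and 25 and comes back at 27. Acid 25 is iodolactonised (I2, NaHCO3, MeCN) to the bridged (iodomethyl) lactone F2, which already fixes C1′. The primary radical from F2 (Bu3SnH, AIBN, slow addition, PhH, 80 °C, Giese addition) adds to C1 of enone 13 on the face away from CH2OTBS, and a short DBU equilibration of C7a should give keto lactone F3. MeLi/CeCl3 at −78 °C, as in step 9, then converts F3 into 27.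

Step 17. The tertiary C1′ radical or cation may lose a proton (alkene isomers in ring A) or be reduced before the carboxylate reaches across the ring in the boat form. The fallback sets out from 26 and comes back at 27. Iodolactonisation (I2, NaHCO3, MeCN, 0 °C) closes the same bridged lactone through the iodonium ion and gives iodo lactone F4 with iodine on C8. Radical deiodination with (Me3Si)3SiH/AIBN (PhMe, 80 °C), faster for the secondary iodide than for the hindered bromides, then gives 27.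

Further compounds
F1 | step 5 | (3aR,4S)-4-bromo-3a-(TBSOCH2)-7-(TIPSO)-2,3,3a,4,5,6-hexahydro-1H-indene-4-carbaldehyde (enantiomer of 8) | C1CC[C@@]2(CO[Si](C)(C)C(C)(C)C)[C@](Br)(C=O)CCC(O[Si](C(C)C)(C(C)C)C(C)C)=C21
F2 | step 16 | 4-bromo-1-(iodomethyl)-5,5-dimethyl-2-oxabicyclo[2.2.2]octan-3-one (ring configuration as in 27) | O=C1O[C@]2(CI)CC[C@@]1(Br)C(C)(C)C2
F3 | step 16 | 7-oxo analogue of 27 lacking the C7 methyl group (keto lactone, trans ring fusion) | O=C1O[C@]2(C[C@@H]3CC[C@]4(CO[Si](C)(C)C(C)(C)C)[C@@H](Br)CCC(=O)[C@@H]34)CC[C@@]1(Br)C(C)(C)C2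
F4 | step 17 | C8-iodo analogue of 27 (iodo lactone, C8 epimers) | O=C1O[C@]2(C(I)[C@@H]3CC[C@]4(CO[Si](C)(C)C(C)(C)C)[C@@H](Br)CC[C@@](C)(O)[C@@H]34)CC[C@@]1(Br)C(C)(C)C2
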